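## The problem

Compound 18 is a tetrahydrofuran (ring atoms O1, C2, C3, C4, C5; this numbering is used throughout). C2 carries a 4-hydroxy-3-methoxyphenyl ring, C3 a hydroxymethyl group, C4 a 4-hydroxy-3,5-dimethoxybenzoyl group, and C5 is a bare methylene. The three contiguous stereocentres are (2S,3R,4S): aryl and aroyl sit on one face and CH2OH on the other, so each neighbouring pair is trans. Two of the centres can be corrected by equilibration. C4 is α to the aryl ketone, and C3 is α to a carbonyl for as long as its branch is an ester; in both cases trans to the neighbours is the stable arrangement. C2 is a benzylic ether carbon that no base can repair, so the absolute configuration must enter at C2, or at a centre tied to C2 in the same event. The molecule is fragile in three places: the C2–O1 bond is benzylic and para to oxygen (it ionises in acid and can be hydrogenolysed), the β-alkoxy ketone can epimerise or open in base, and the free phenols are easily oxidised. The ketone should therefore appear late and the phenols stay masked to the end. The feature that opens the route is that O1–C5H2–C4H, with a vinyl group on C4, is racemic 2-vinyloxirane 4 after ionisation of its allylic C–O bond, while C2–C3 is the double bond of the arylidene malonate 3. The vinyl carbon is the latent ketone carbon and one malonate ester the latent CH2OH.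

## Retrosynthesis

18 ⇒ 17. The last cut is at the two phenolic O–benzyl bonds. Benzyl aryl ethers should survive zerovalent palladium, hot chloride, alkoxide, hydride and an aryllithium, and they leave under neutral conditions. The primary alcohol of 17 is deliberately free, so the final step only has to remove the fast-cleaving aryl ethers and can be stopped before the C2–O1 bond or the ketone is touched.

17 ⇒ 16 ⇒ 15. No skeletal bond is cut here. The ketone goes back to the benzylic carbinol of diol 16, and the primary alcohol of 16 to the methyl ester of 15. Reducing the ester before the aryl group is attached would force a protecting group onto the primary alcohol and an alkyl benzyl ether into the final hydrogenolysis. Keeping the ester until the arene is in place saves that step. The forward reactions must reduce an ester next to a benzylic alkoxide and then oxidise a benzylic alcohol in the presence of a primary one.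

15 ⇒ 11 + 13. The bond between the carbinol carbon and the dimethoxyaryl ring is cut, giving aldehyde 11 and the aryllithium 14 made from bromide 13, itself the benzyl ether of phenol 12. A Friedel–Crafts acylation of the arene by a C4 acid derivative would form the same bond, but it puts a strong Lewis acid next to the acid-labile C2–O1 bond. The aldehyde route runs at low temperature and asks only that 14 choose the aldehyde over a hindered methyl ester.

11 ⇒ 9. The aldehyde comes from oxidative cleavage of the vinyl group of 9. A vinyl group is the simplest acyl-carbon equivalent that tolerates decarboxylation and base, and it is what the key step leaves at C4. The forward cleavage must spare two electron-rich arenes, which argues for a dihydroxylation–glycol cleavage over ozone.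

9 ⇒ 8 ⇒ 7. The C3–H bond is traced to a second ester. Monoester 9 is the all-trans isomer of the epimer mixture 8, which arises from diester 7 by loss of one methoxycarbonyl group. This is where C3 is set: as an ester α-carbon it can equilibrate to the isomer trans to both the aryl and the vinyl group. In 7, C3 is not a stereocentre, so the key step has one centre fewer to control.

7 ⇒ 3 + 4. The bonds O1–C2 and C3–C4 are cut together. This takes the ring apart into arylidene malonate 3 (C2 and C3) and racemic 2-vinyloxirane 4 (O1, C5, C4 and the vinyl group), joined in the forward sense through zwitterions 5 and 6. Against a C2–C3 or C4–C5 cut, this pairing uses one achiral and one racemic building block and lets a chiral palladium catalyst supply the absolute configuration. The forward reaction must deliver the 2,4-cis ring as a single enantiomer, (2R,4S) in 7, which becomes (2S,…,4S) once an ester is lost and the priorities change.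

3 ⇒ 1 + 2. The C=C bond of 3 is cut by a Knoevenagel disconnection to the benzyl-protected aldehyde 1 and dimethyl malonate 2, both simple commercial materials.

## Roads not taken

Alternative 1: Prins–pinacol rearrangement of an allylic acetal.
- **Cut:** C2–C3 and C4–C5 together. The precursor is dioxolane A1, whose acetal carbon carries the benzylated guaiacyl ring and whose quaternary C4 bears the benzylated syringyl ring and an (E)-3-benzyloxypropenyl group.
- **Forward step:** SnCl4 would open A1 to an oxocarbenium ion. The far alkene carbon attacks it (C2–C3), then the ring methylene shifts from the carbinol carbon to the new cation (C4–C5) as the carbinol becomes the ketone, giving the tribenzyl ether A2.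
- **Merits:** ring, ketone and all three stereocentres arise in one step, and A2 is a single hydrogenolysis from 18. In steps after the key event this road is clearly better; the chosen plan needs eight further operations.
- **Weak points:**
  - The stereochemical information sits in the quaternary carbinol centre of A1, which is destroyed in the reaction. A1 must therefore be made as a single enantiomer at a tertiary, benzylic and allylic alcohol.
  - That same C–O bond, flanked by an electron-rich arene and an alkene, is the easiest bond in A1 to ionise, and SnCl4 may break it instead of the acetal.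
  - The alkene is 1,2-disubstituted with an allylic oxygen, so the Prins cation is secondary and poorly supported.
  - The electron-rich aryl group competes with the ring methylene as the migrating group, which would give a six-membered ketone.
- **Comparison:** the chosen plan sets against the shorter endgame a key step fed by an achiral alkene and a racemic epoxide, with no cation next to the sensitive arenes.

Alternative 2: alkoxymethyl radical cyclization onto an aryl enol acetate.
- **Cut:** C4–C5. The precursor A3 is an open chain in which the C2 oxygen carries a phenylselanylmethyl group, C3 its benzyloxymethyl branch, and C4 is the alkene carbon of the enol acetate of the aryl ketone.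
- **Forward step:** Bu3SnH with AIBN turns the selenide into an alkoxymethyl radical that closes 5-exo onto C4. The benzylic α-acetoxy radical then takes hydrogen to give A4.
- **Merits:** neutral conditions and a fast ring closure. The C3 branch (trans to the new group) and the C2 aryl group (1,3-cis) both steer C4 to the all-trans arrangement. This substrate control is easier to predict than the ligand control of the chosen plan, and in that respect the road is better.
- **Weak points:**
  - C2 and C3 of A3 must be set beforehand by stoichiometric chiral control.
  - The selenide has to be placed on a hindered benzylic alcohol.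
  - A nucleophilic radical meets an electron-rich enol acetate, so closure is slowed and premature reduction competes.
  - Tin and selenium are used in full equivalents.
  - A4 still needs acetate cleavage, oxidation and a hydrogenolysis that includes an alkyl benzyl ether.
- **Comparison:** the chosen plan sets against the better predictability a catalytic ring construction that creates two stereocentres from 3 and 4 in one step, and a shorter path to its key precursor.

Alternative 3: donor–acceptor cyclopropane and formaldehyde (3+2) annulation.
- **Cut:** O1–C2 and C4–C5. The partners are cyclopropane diester A5 and formaldehyde A6.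
- **Forward step:** Sn(OTf)2 activates A5, the oxygen of A6 bonds to the benzylic carbon and the malonate carbon adds to the carbon of A6, giving A7.
- **Merits:** a cheap Lewis acid catalyst. The C3 branch is already at the right oxidation level, and the relative configuration at C2 and C3 follows stereospecifically from A5. On these points the road is as good as or better than the chosen one.
- **Weak points:**
  - The oxygen enters with inversion at the benzylic carbon while the neighbouring carbon keeps its configuration. The 4,5-trans ring of A7 therefore demands the cis-disubstituted cyclopropane A5 as a single enantiomer, which is the harder isomer to make.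
  - The para-alkoxyaryl donor favours full ionisation of A5, which erodes both the enantiomeric purity and the stereospecificity.
  - A6 must be generated from its polymer and is a poor partner in this annulation.
  - In A7 the diester sits at C4, where one ester must be removed and the other turned into an aryl ketone. This costs as many steps as the chosen endgame.
- **Comparison:** the chosen plan places the diester at C3, where the epimerisable ester stage sets C3 trans to both neighbours, and takes its absolute configuration from a catalyst, not from a pre-made chiral cyclopropane.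

Key step: step 2

Assumption: the (1S,2S) antipode of the diphosphine is written for the (2R,4S) adduct by analogy with its branched-selective openings of 4. The sense of induction with a tethered malonate must be confirmed on the first run, and the (1R,2R) antipode is used if it proves opposite.

Assumption: aldehyde 1 and phenol 12 are purchased.

## Route

Step 1
Reactants: 1 4-(benzyloxy)-3-methoxybenzaldehyde; 2 dimethyl malonate
Product: 3 dimethyl 2-[4-(benzyloxy)-3-methoxybenzylidene]malonate
Conditions: piperidine (cat.), AcOH (cat.), toluene, reflux, azeotropic removal of water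
Reagents that add atoms: none
Why: Knoevenagel condensation; removal of water drives the electron-rich aldehyde to the arylidene malonate, and the two identical esters leave no alkene geometry to control.

Step 2
Reactants: 3 dimethyl 2-[4-(benzyloxy)-3-methoxybenzylidene]malonate; 4 racemic 2-vinyloxirane
Product: 7 dimethyl (2R,4S)-2-[4-(benzyloxy)-3-methoxyphenyl]-4-vinyltetrahydrofuran-3,3-dicarboxylate (2,4-cis), via allylpalladium alkoxide zwitterion 5 (not isolated), via open-chain malonate zwitterion 6 (not isolated)
Conditions: Pd2(dba)3·CHCl3 (2.5 mol %), (1S,2S)-N,N'-bis[2-(diphenylphosphino)benzoyl]cyclohexane-1,2-diamine (7.5 mol %), THF, 25 to 40 °C; 4 (1.5 equiv) added slowly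
Reagents that add atoms: none
Why: Zerovalent palladium opens racemic 4 with inversion to zwitterion 5, whose alkoxide adds reversibly to the benzylidene carbon of 3 (oxa-Michael addition) to give the tethered malonate 6; the malonate carbon then attacks the internal allyl carbon on the face away from palladium, forming O1–C2 and C3–C4 and returning the catalyst. The closest known reaction type is the palladium-catalysed formal (3+2) cycloaddition of vinyl epoxides with doubly activated alkenes, joined here to the dynamic kinetic asymmetric opening of 4 for which this diphosphine class is established. The one ring formed, the tetrahydrofuran, closes in the 5-exo mode at the allyl unit; the only alternative, 7-endo attack at the terminal allyl carbon, is disfavoured by ring size. C4 is set by the ligand: the two diastereomeric allyl complexes that arise from the two enantiomers of 4 interconvert by π–σ–π isomerisation, and because capture by the only moderately electrophilic 3 is slow, this equilibration should be complete before the C–C bond forms. C2 is set under substrate control in the same closure: both C2 epimers of 6 stay in equilibrium with 3 and 5, and the epimer that closes with the aryl group and the allyl residue both pseudo-equatorial on the forming envelope leads to the 2,4-cis ring. The step needs branched regioselectivity, which the tether in 6 secures, and it needs the alkoxide to be captured before 5 isomerises or oligomerises, which is why 4 is added slowly to a concentrated solution of 3. C3 carries two identical esters and is not a stereocentre at this stage.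

Step 3
Reactants: 7 dimethyl (2R,4S)-2-[4-(benzyloxy)-3-methoxyphenyl]-4-vinyltetrahydrofuran-3,3-dicarboxylate
Product: 8 methyl (2S,4S)-2-[4-(benzyloxy)-3-methoxyphenyl]-4-vinyltetrahydrofuran-3-carboxylate as a mixture of C3 epimers
Conditions: LiCl, H2O (2 equiv), DMSO, 150 °C
Reagents that add atoms: none
Why: Krapcho dealkoxycarbonylation: chloride demethylates one ester by SN2 attack at the methyl group, the carboxylate loses CO2 and water protonates the ester enolate. Protonation from the face away from the cis aryl and vinyl groups should favour the all-cis ester, so the product is taken on as the epimer mixture; C2 and C4 are untouched, and only the C2 descriptor changes with the loss of one ester.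

Step 4
Reactants: 8 methyl (2S,4S)-2-[4-(benzyloxy)-3-methoxyphenyl]-4-vinyltetrahydrofuran-3-carboxylate (C3 epimers)
Product: 9 methyl (2S,3S,4S)-2-[4-(benzyloxy)-3-methoxyphenyl]-4-vinyltetrahydrofuran-3-carboxylate (all-trans)
Conditions: NaOMe (0.3 equiv), MeOH, 50 °C
Reagents that add atoms: none
Why: Base-mediated epimerisation through the ester enolate (thermodynamic control); only the (3S) isomer has the ester trans to both the aryl and the vinyl neighbour, so the mixture should converge on it. C2 and C4 carry no acidic hydrogen, and ring opening by β-elimination would be the reverse of a 5-endo closure and is expected to be slow.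

Step 5
Reactants: 9 methyl (2S,3S,4S)-2-[4-(benzyloxy)-3-methoxyphenyl]-4-vinyltetrahydrofuran-3-carboxylate
Product: 11 methyl (2S,3S,4S)-2-[4-(benzyloxy)-3-methoxyphenyl]-4-formyltetrahydrofuran-3-carboxylate, via vicinal diol 10 (not isolated)
Conditions: K2OsO4·2H2O (2 mol %), NaIO4 (4 equiv), 2,6-lutidine, 1,4-dioxane–H2O, rt
Reagents that add atoms: sodium periodate NaIO4, [Na+].[O-]I(=O)(=O)=O (the aldehyde oxygen, relayed by OsO4)
Why: Lemieux–Johnson oxidation: catalytic dihydroxylation of the monosubstituted alkene to diol 10 and glycol cleavage by NaIO4 in the same flask, which leaves untouched the electron-rich arenes that ozone would attack. 2,6-Lutidine keeps the medium near neutral, and C4, now α to the aldehyde, is already in its stable trans arrangement.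

Step 6
Reactants: 12 4-bromo-2,6-dimethoxyphenol
Product: 13 2-(benzyloxy)-5-bromo-1,3-dimethoxybenzene
Conditions: BnBr, K2CO3, DMF, rt
Reagents that add atoms: benzyl bromide, BrCc1ccccc1
Why: Williamson ether synthesis on a phenoxide; the benzyl ether masks the acidic phenol for the halogen–lithium exchange that follows.

Step 7
Reactants: 13 2-(benzyloxy)-5-bromo-1,3-dimethoxybenzene; 11 methyl (2S,3S,4S)-2-[4-(benzyloxy)-3-methoxyphenyl]-4-formyltetrahydrofuran-3-carboxylate
Product: 15 methyl (2S,3S,4S)-4-{[4-(benzyloxy)-3,5-dimethoxyphenyl](hydroxy)methyl}-2-[4-(benzyloxy)-3-methoxyphenyl]tetrahydrofuran-3-carboxylate (both carbinol epimers), via aryllithium 14 (not isolated)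
Conditions: 13 (1.3 equiv), n-BuLi (1.25 equiv), THF, −78 °C; then added to 11 in THF, −78 °C; then H2O
Reagents that add atoms: none
Why: Bromine–lithium exchange gives 14, which undergoes 1,2-addition to the aldehyde far faster than to the hindered methyl ester at −78 °C. The new carbinol centre is not controlled and is removed by the later oxidation; any lactone formed from the alkoxide and the ester would be reduced to the same diol in step 8.

Step 8
Reactants: 15 methyl (2S,3S,4S)-4-{[4-(benzyloxy)-3,5-dimethoxyphenyl](hydroxy)methyl}-2-[4-(benzyloxy)-3-methoxyphenyl]tetrahydrofuran-3-carboxylate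
Product: 16 {(2S,3R,4S)-4-{[4-(benzyloxy)-3,5-dimethoxyphenyl](hydroxy)methyl}-2-[4-(benzyloxy)-3-methoxyphenyl]tetrahydrofuran-3-yl}methanol (both carbinol epimers)
Conditions: LiAlH4, THF, 0 °C to rt; then H2O, aq. NaOH
Reagents that add atoms: none
Why: LiAlH4 reduction of the ester to the primary alcohol; benzyl ethers and the ring are inert, and C3 is no longer epimerisable once reduced. The work-up is basic because the electron-rich benzylic carbinol would ionise in acid.

Step 9
Reactants: 16 {(2S,3R,4S)-4-{[4-(benzyloxy)-3,5-dimethoxyphenyl](hydroxy)methyl}-2-[4-(benzyloxy)-3-methoxyphenyl]tetrahydrofuran-3-yl}methanol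
Product: 17 [4-(benzyloxy)-3,5-dimethoxyphenyl]{(3S,4R,5S)-5-[4-(benzyloxy)-3-methoxyphenyl]-4-(hydroxymethyl)tetrahydrofuran-3-yl}methanone
Conditions: MnO2 (activated, excess), CH2Cl2, rt
Reagents that add atoms: none
Why: Chemoselective benzylic oxidation: MnO2 oxidises the electron-rich benzylic carbinol of either epimer and leaves the saturated primary alcohol. C4 becomes α to the ketone but is already trans to the C3 branch, and the trans hydroxy ketone cannot close to a strained trans-fused hemiketal.

Step 10
Reactants: 17 [4-(benzyloxy)-3,5-dimethoxyphenyl]{(3S,4R,5S)-5-[4-(benzyloxy)-3-methoxyphenyl]-4-(hydroxymethyl)tetrahydrofuran-3-yl}methanone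
Product: 18 (4-hydroxy-3,5-dimethoxyphenyl)[(3S,4R,5S)-5-(4-hydroxy-3-methoxyphenyl)-4-(hydroxymethyl)tetrahydrofuran-3-yl]methanone
Conditions: H2 (1 atm), 10% Pd/C, EtOAc–MeOH, rt, stopped after uptake of two equivalents
Reagents that add atoms: none
Why: Hydrogenolysis of the two aryl benzyl ethers, the fastest class of benzyl ether to cleave. The ketone, deactivated by its para oxygen, and the cyclic benzylic C2–O1 bond should survive short exposure at atmospheric pressure in a neutral solvent.

## Compound list

1 | 4-(benzyloxy)-3-methoxybenzaldehyde | COc1cc(C=O)ccc1OCc1ccccc1 | starting material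
2 | dimethyl malonate | COC(=O)CC(=O)OC | starting material
3 | dimethyl 2-[4-(benzyloxy)-3-methoxybenzylidene]malonate | COC(=O)C(=Cc1ccc(OCc2ccccc2)c(OC)c1)C(=O)OC | intermediate
4 | racemic 2-vinyloxirane | C=CC1CO1 | starting material
5 | (1-oxidobut-3-en-2-yl)palladium cation, the allylpalladium alkoxide zwitterion from 4 (diphosphine on palladium omitted; drawn as the σ-allyl form bonded at the internal carbon) | [O-]CC([Pd+])C=C | intermediate
6 | open-chain oxa-Michael adduct of 5 and 3: malonate carbanion tethered through O1 to the cationic allylpalladium unit (diphosphine omitted; both C2 epimers) | COC(=O)[C-](C(=O)OC)C(OCC([Pd+])C=C)c1ccc(OCc2ccccc2)c(OC)c1 | intermediate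
7 | dimethyl (2R,4S)-2-[4-(benzyloxy)-3-methoxyphenyl]-4-vinyltetrahydrofuran-3,3-dicarboxylate | COc1cc([C@H]2OC[C@@H](C=C)C2(C(=O)OC)C(=O)OC)ccc1OCc1ccccc1 | intermediate
8 | methyl (2S,4S)-2-[4-(benzyloxy)-3-methoxyphenyl]-4-vinyltetrahydrofuran-3-carboxylate, mixture of C3 epimers | COc1cc([C@H]2OC[C@@H](C=C)C2C(=O)OC)ccc1OCc1ccccc1 | intermediate
9 | methyl (2S,3S,4S)-2-[4-(benzyloxy)-3-methoxyphenyl]-4-vinyltetrahydrofuran-3-carboxylate | COc1cc([C@H]2OC[C@@H](C=C)[C@@H]2C(=O)OC)ccc1OCc1ccccc1 | intermediate
10 | methyl (2S,3S,4S)-2-[4-(benzyloxy)-3-methoxyphenyl]-4-(1,2-dihydroxyethyl)tetrahydrofuran-3-carboxylate, both side-chain carbinol epimers | COc1cc([C@H]2OC[C@@H](C(O)CO)[C@@H]2C(=O)OC)ccc1OCc1ccccc1 | intermediate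
11 | methyl (2S,3S,4S)-2-[4-(benzyloxy)-3-methoxyphenyl]-4-formyltetrahydrofuran-3-carboxylate | COc1cc([C@H]2OC[C@@H](C=O)[C@@H]2C(=O)OC)ccc1OCc1ccccc1 | intermediate
12 | 4-bromo-2,6-dimethoxyphenol | COc1cc(Br)cc(OC)c1O | starting material
13 | 2-(benzyloxy)-5-bromo-1,3-dimethoxybenzene | COc1cc(Br)cc(OC)c1OCc1ccccc1 | intermediate
14 | [4-(benzyloxy)-3,5-dimethoxyphenyl]lithium | [Li]c1cc(OC)c(OCc2ccccc2)c(OC)c1 | intermediate
15 | methyl (2S,3S,4S)-4-{[4-(benzyloxy)-3,5-dimethoxyphenyl](hydroxy)methyl}-2-[4-(benzyloxy)-3-methoxyphenyl]tetrahydrofuran-3-carboxylate, both carbinol epimers | COc1cc([C@H]2OC[C@@H](C(O)c3cc(OC)c(OCc4ccccc4)c(OC)c3)[C@@H]2C(=O)OC)ccc1OCc1ccccc1 | intermediate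
16 | {(2S,3R,4S)-4-{[4-(benzyloxy)-3,5-dimethoxyphenyl](hydroxy)methyl}-2-[4-(benzyloxy)-3-methoxyphenyl]tetrahydrofuran-3-yl}methanol, both carbinol epimers | COc1cc([C@H]2OC[C@@H](C(O)c3cc(OC)c(OCc4ccccc4)c(OC)c3)[C@@H]2CO)ccc1OCc1ccccc1 | intermediate
17 | [4-(benzyloxy)-3,5-dimethoxyphenyl]{(3S,4R,5S)-5-[4-(benzyloxy)-3-methoxyphenyl]-4-(hydroxymethyl)tetrahydrofuran-3-yl}methanone (name positions 5, 4, 3 are C2, C3, C4 of the text) | COc1cc([C@H]2OC[C@@H](C(=O)c3cc(OC)c(OCc4ccccc4)c(OC)c3)[C@@H]2CO)ccc1OCc1ccccc1 | intermediate
18 | (4-hydroxy-3,5-dimethoxyphenyl)[(3S,4R,5S)-5-(4-hydroxy-3-methoxyphenyl)-4-(hydroxymethyl)tetrahydrofuran-3-yl]methanone | COc1cc([C@H]2OC[C@@H](C(=O)c3cc(OC)c(O)c(OC)c3)[C@@H]2CO)ccc1O | target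

## Step count and least certain steps

Total step count: 10. Longest linear sequence: 9 steps (from 1 through steps 1–5 and 7–10); step 6 is a one-step side branch.

**Step 2 (key step).** Capture of zwitterion 5 by the electron-rich arylidene diester may be too slow, so that isomerisation of the opened epoxide and oligomerisation take over. A second concern is incomplete cis selectivity in the ring closure. A C2 error cannot be repaired later, so the trans isomer would have to be removed by chromatography at this stage.
- Fallback: from 1, condensation with 2,2-dimethyl-1,3-dioxane-4,6-dione gives the arylidene dione F1. It is a far stronger acceptor than 3 and a known partner of vinyl epoxides in this palladium-catalysed (3+2) reaction.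
- With 4 and the same catalyst, F1 should give the spiro adduct F2 (2,4-cis).
- NaOMe in MeOH opens the dioxanedione ring with loss of acetone to the half-ester F3. Acidifying and warming in toluene removes CO2 and returns to the route at 8.

**Step 3.** Demethylation at the hindered quaternary diester may be slow. At the temperature then needed, the ester enolate released on decarboxylation could expel O1 and open the ring.
- Fallback: from 7, both esters are hydrolysed with KOH in aqueous ethylene glycol at reflux to the diacid F4.
- F4 loses CO2 on heating in toluene–pyridine through its cyclic hydrogen-bonded form, without a free enolate, to give the monoacid F5.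
- MeI and K2CO3 in DMF then give 8.

**Step 7.** The basic aryllithium may deprotonate the α-branched aldehyde (loss of material and epimerisation at C4 on quench), or attack the methyl ester once the aldehyde is consumed.
- Fallback: from 13, exchange with n-BuLi (14), B(OMe)3 and aqueous acid give the boronic acid F6.
- Its 1,2-addition to 11, catalysed by Rh(acac)(CO)2 and dppf in aqueous dimethoxyethane at 80 °C, is a neutral arylation that leaves esters and α-centres alone. It returns to the route at 15.

**Step 9.** Oxidation may spread to the primary alcohol, or stall on the more hindered carbinol epimer.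
- Fallback: from 16, TBSCl and imidazole silylate the primary hydroxyl selectively to the silyl ether F7.
- Dess–Martin oxidation of the remaining carbinol gives the silyloxy ketone F8.
- TBAF buffered with AcOH frees the alcohol, which is 17.

**Step 10.** Reduction may run on after debenzylation, with hydrogenolysis of the benzylic C2–O1 bond or reduction of the aryl ketone.
- Fallback: from 17, BCl3 with pentamethylbenzene as benzyl-cation trap in CH2Cl2 at −78 °C cleaves the two aryl benzyl ethers without hydrogen and gives 18 directly. No new compound is involved.

## Further compounds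

F1 | step 2 | 5-[4-(benzyloxy)-3-methoxybenzylidene]-2,2-dimethyl-1,3-dioxane-4,6-dione | COc1cc(C=C2C(=O)OC(C)(C)OC2=O)ccc1OCc1ccccc1
F2 | step 2 | (1R,4S)-1-[4-(benzyloxy)-3-methoxyphenyl]-4-ethenyl-8,8-dimethyl-2,7,9-trioxaspiro[4.5]decane-6,10-dione | COc1cc([C@H]2OC[C@@H](C=C)C23C(=O)OC(C)(C)OC3=O)ccc1OCc1ccccc1
F3 | step 2 | (2R,4S)-2-[4-(benzyloxy)-3-methoxyphenyl]-3-(methoxycarbonyl)-4-vinyltetrahydrofuran-3-carboxylic acid, C3 epimers | COc1cc([C@H]2OC[C@@H](C=C)C2(C(=O)O)C(=O)OC)ccc1OCc1ccccc1
F4 | step 3 | (2R,4S)-2-[4-(benzyloxy)-3-methoxyphenyl]-4-vinyltetrahydrofuran-3,3-dicarboxylic acid | COc1cc([C@H]2OC[C@@H](C=C)C2(C(=O)O)C(=O)O)ccc1OCc1ccccc1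
F5 | step 3 | (2S,4S)-2-[4-(benzyloxy)-3-methoxyphenyl]-4-vinyltetrahydrofuran-3-carboxylic acid, C3 epimers | COc1cc([C@H]2OC[C@@H](C=C)C2C(=O)O)ccc1OCc1ccccc1
F6 | step 7 | [4-(benzyloxy)-3,5-dimethoxyphenyl]boronic acid | COc1cc(B(O)O)cc(OC)c1OCc1ccccc1
F7 | step 9 | [4-(benzyloxy)-3,5-dimethoxyphenyl]{(3S,4R,5S)-5-[4-(benzyloxy)-3-methoxyphenyl]-4-[(tert-butyldimethylsilyloxy)methyl]tetrahydrofuran-3-yl}methanol, both carbinol epimers | COc1cc([C@H]2OC[C@@H](C(O)c3cc(OC)c(OCc4ccccc4)c(OC)c3)[C@@H]2CO[Si](C)(C)C(C)(C)C)ccc1OCc1ccccc1
F8 | step 9 | [4-(benzyloxy)-3,5-dimethoxyphenyl]{(3S,4R,5S)-5-[4-(benzyloxy)-3-methoxyphenyl]-4-[(tert-butyldimethylsilyloxy)methyl]tetrahydrofuran-3-yl}methanone | COc1cc([C@H]2OC[C@@H](C(=O)c3cc(OC)c(OCc4ccccc4)c(OC)c3)[C@@H]2CO[Si](C)(C)C(C)(C)C)ccc1OCc1ccccc1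
F0 | step 10 | none | none
A1 | alternative 1 | 2-[4-(benzyloxy)-3-methoxyphenyl]-4-[4-(benzyloxy)-3,5-dimethoxyphenyl]-4-[(E)-3-(benzyloxy)prop-1-enyl]-1,3-dioxolane (one enantiomer at the quaternary carbon would be required; the two ring centres are left open) | COc1cc(C2OCC(/C=C/COCc3ccccc3)(c3cc(OC)c(OCc4ccccc4)c(OC)c3)O2)ccc1OCc1ccccc1
A2 | alternative 1 | [4-(benzyloxy)-3,5-dimethoxyphenyl]{(3S,4R,5S)-5-[4-(benzyloxy)-3-methoxyphenyl]-4-[(benzyloxy)methyl]tetrahydrofuran-3-yl}methanone | COc1cc([C@H]2OC[C@@H](C(=O)c3cc(OC)c(OCc4ccccc4)c(OC)c3)[C@@H]2COCc2ccccc2)ccc1OCc1ccccc1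
A3 | alternative 2 | (3R,4S)-4-[4-(benzyloxy)-3-methoxyphenyl]-1-[4-(benzyloxy)-3,5-dimethoxyphenyl]-3-[(benzyloxy)methyl]-4-[(phenylselanyl)methoxy]but-1-en-1-yl acetate (either alkene geometry) | COc1cc([C@@H](OC[Se]c2ccccc2)[C@@H](COCc2ccccc2)C=C(OC(C)=O)c2cc(OC)c(OCc3ccccc3)c(OC)c2)ccc1OCc1ccccc1
A4 | alternative 2 | [4-(benzyloxy)-3,5-dimethoxyphenyl]{(3S,4R,5S)-5-[4-(benzyloxy)-3-methoxyphenyl]-4-[(benzyloxy)methyl]tetrahydrofuran-3-yl}methyl acetate, both epimers at the acetoxy carbon | COc1cc([C@H]2OC[C@@H](C(OC(C)=O)c3cc(OC)c(OCc4ccccc4)c(OC)c3)[C@@H]2COCc2ccccc2)ccc1OCc1ccccc1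
A5 | alternative 3 | dimethyl cis-2-[4-(benzyloxy)-3-methoxyphenyl]-3-[(tert-butyldimethylsilyloxy)methyl]cyclopropane-1,1-dicarboxylate, enantiomer as drawn | COc1cc([C@H]2[C@@H](CO[Si](C)(C)C(C)(C)C)C2(C(=O)OC)C(=O)OC)ccc1OCc1ccccc1
A6 | alternative 3 | formaldehyde | C=O
A7 | alternative 3 | dimethyl 4,5-trans-5-[4-(benzyloxy)-3-methoxyphenyl]-4-[(tert-butyldimethylsilyloxy)methyl]tetrahydrofuran-3,3-dicarboxylate, enantiomer as drawn | COc1cc([C@H]2OCC(C(=O)OC)(C(=O)OC)[C@@H]2CO[Si](C)(C)C(C)(C)C)ccc1OCc1ccccc1
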